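**Retrosynthetic overview**
1. Target 22 comes from diol 20 by acetylation of 14-OH and 15-OH. The only ring (C15–C1–C2–C3–C4) comes from acyclic keto-enal 19 by an intramolecular vinylogous aldol of C4 onto the C15 ketone. This is the same C4–C15 bond and C15 carbinol that the oxidised-casbene → lathyrane/jatrophane pathway is thought to make by aldol.
2. The C7 aldehyde and C8 methyl ketone are the two ends of the C7–C8 retro-aldol scission of a 7-hydroxy-9-oxo-jatrophane; they are carried through as such. C11=C12 comes from cross-metathesis of 13 with enone 17.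
3. C3–C4 comes from a Felkin-controlled vinylogous Mukaiyama aldol of γ-keto aldehyde 8 with tiglaldehyde dienol silane 10. C4 of tiglaldehyde thus acts twice as nucleophile (formal 4+1 annulation over steps 5 and 10).
4. C1–C2 comes from enantioselective α-enolation of propanal with enol silane 6. C13–C14 comes from anti-crotylboration of methylglyoxal.
5. Ring order: one ring only, closed in step 10. C13, C14, C2 and C3 are set before it; C4 and C15 are set in it.

Assumption: atoms carry jatrophane numbers (ring C15–C1–C2–C3–C4; enal C5=C6–C7; side chain C14 to C8), the target being read as a 7,8-seco-jatrophane.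
Assumption: (R)-TRIP gives Re-face crotylboration and the (2S,5S)-imidazolidinone gives Si-face coupling, as in their usual models; if either sense is opposite, the mirror-image catalyst is used.

**Step 1**
Reactants: 1 methylglyoxal (anhydrous monomer freshly distilled from the commercial 40% aqueous solution); 2 (E)-crotylboronic acid pinacol ester
Product: 4 (3R,4R)-3-hydroxy-4-methylhex-5-en-2-one, via O-pinacolboryl ester 3 (not isolated)
Conditions: (R)-TRIP [(R)-3,3′-bis(2,4,6-triisopropylphenyl)-1,1′-binaphthyl-2,2′-diyl hydrogen phosphate] (5 mol%), 4 Å MS, toluene, −78 → −40 °C; H2O work-up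
Reagents that add atoms: none
Why: Chiral-phosphoric-acid-catalysed crotylboration of the aldehyde (the ketone is inert to a pinacol boronate), in which the closed chair transition state turns the E geometry into the anti C13/C14 relationship and the (R)-catalyst directs attack to the Re face, giving 14R,13R.

**Step 2**
Reactants: 4
Product: 6 (3R,4R)-4-methyl-2,3-bis[(triethylsilyl)oxy]hexa-1,5-diene, via dilithium diolate 5 (not isolated)
Conditions: LiN(i-Pr)2 (2.2 equiv), THF, −78 °C; Et3SiCl (2.5 equiv), −78 → 0 °C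
Reagents that add atoms: chlorotriethylsilane CC[Si](Cl)(CC)CC
Why: Kinetic enolate formation and O-silylation, in which the alkoxide formed first deactivates the neighbouring C14–H so that the second deprotonation occurs only at the methyl group (C1), and both oxygens are capped in one operation without touching a stereocentre.

**Step 3**
Reactants: 6; 7 propanal (3 equiv)
Product: 8 (2R,5R,6R)-2,6-dimethyl-4-oxo-5-[(triethylsilyl)oxy]oct-7-enal
Conditions: (2S,5S)-5-benzyl-2-tert-butyl-3-methylimidazolidin-4-one·CF3CO2H (20 mol%), (NH4)2Ce(NO3)6 (2.2 equiv), 2,6-di-tert-butylpyridine (2 equiv), H2O (2 equiv), acetone, −20 °C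
Reagents that add atoms: none
Why: Organo-SOMO α-enolation of an aldehyde, in which the propanal enamine is oxidised by tetravalent cerium to a radical cation that adds to the enol silane on its Si face (the benzyl group of the catalyst blocks the Re face) to set C2 as R, and a second oxidation with loss of silyl gives the C15 ketone.

**Step 4**
Reactants: 9 tiglaldehyde [(E)-2-methylbut-2-enal]
Product: 10 (1E)-1-[(tert-butyldimethylsilyl)oxy]-2-methylbuta-1,3-diene
Conditions: t-BuMe2SiOTf, Et3N, Et2O, 0 °C → rt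
Reagents that add atoms: tert-butyldimethylsilyl trifluoromethanesulfonate CC(C)(C)[Si](C)(C)OS(=O)(=O)C(F)(F)F
Why: Soft enolisation of an enal (silyl triflate plus amine) by γ-deprotonation gives the 1-silyloxydiene as the favoured 1E isomer, with no stereocentre involved.

**Step 5**
Reactants: 8; 10
Product: 12 (2E,5R,6R,9R,10R)-5-hydroxy-2,6,10-trimethyl-8-oxo-9-[(triethylsilyl)oxy]dodeca-2,11-dienal, via difluoroboryl aldolate 11 (not isolated)
Conditions: BF3·OEt2 (1.1 equiv), CH2Cl2/Et2O, −78 °C; H2O quench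
Reagents that add atoms: none
Why: Vinylogous Mukaiyama aldol, in which the BF3-activated aldehyde (more electrophilic than the ketone at −78 °C) is attacked by the γ-carbon of the dienol silane under Felkin–Anh control from the α-methyl centre C2, giving the 2,3-syn alcohol at C3 and regenerating the (E)-2-methyl enal.

**Step 6**
Reactants: 12
Product: 13 (2E,5R,6R,9R,10R)-2,6,10-trimethyl-1,8-dioxo-9-[(triethylsilyl)oxy]dodeca-2,11-dien-5-yl benzoate
Conditions: BzCl, pyridine, DMAP (cat.), CH2Cl2, 0 °C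
Reagents that add atoms: benzoyl chloride O=C(Cl)c1ccccc1
Why: DMAP-catalysed acylation of the only free hydroxyl (secondary C3–OH), with no change at any stereocentre.

**Step 7**
Reactants: 14 3-methylbut-2-en-1-ylmagnesium chloride; 15 N-methoxy-N-methylacetamide
Product: 17 3,3-dimethylpent-4-en-2-one, via magnesium hemiaminal chelate 16 (not isolated)
Conditions: THF, −40 → 0 °C; 1 M HCl
Reagents that add atoms: none
Why: Allylic Grignard addition to a Weinreb amide through the γ-carbon (SE2′) builds the quaternary carbon C10, and the stable chelate prevents over-addition.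

**Step 8**
Reactants: 13; 17 (8 equiv)
Product: 18 (2E,5R,6R,9R,10R,11E)-2,6,10,13,13-pentamethyl-1,8,14-trioxo-9-[(triethylsilyl)oxy]pentadeca-2,11-dien-5-yl benzoate
Conditions: second-generation Hoveyda–Grubbs catalyst RuCl2(H2IMes)(=CH-C6H4-2-O-i-Pr) (10 mol%), CH2Cl2, 40 °C
Reagents that add atoms: none
Why: Olefin cross-metathesis between the monosubstituted vinyl group of 13 and the vinyl group on the quaternary carbon of 17 (which does not homodimerise and is used in excess) gives the thermodynamically favoured E C11=C12 alkene, while the trisubstituted enal alkene is inert.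

**Step 9**
Reactants: 18
Product: 19 (2E,5R,6R,9R,10R,11E)-9-hydroxy-2,6,10,13,13-pentamethyl-1,8,14-trioxopentadeca-2,11-dien-5-yl benzoate
Conditions: HF·pyridine, pyridine, THF, 0 °C
Reagents that add atoms: none
Why: Buffered fluoride desilylation frees the C14 hydroxyl needed for chelation in the next step without affecting the benzoate, the enal or any stereocentre.

**Step 10**
Reactants: 19
Product: 20 (1S,2S,3R,5R)-3-hydroxy-3-[(1R,2R,3E)-1-hydroxy-2,5,5-trimethyl-6-oxohept-3-en-1-yl]-5-methyl-2-[(1E)-2-methyl-3-oxoprop-1-en-1-yl]cyclopentyl benzoate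
Conditions: MgBr2·OEt2 (3 equiv), i-Pr2NEt (2.5 equiv), CH2Cl2 (0.01 M), −40 → 0 °C; pH 7 buffer
Reagents that add atoms: none
Why: Proposed new method: a soft-enolisation intramolecular vinylogous aldol in which MgBr2 holds the C14 alkoxide and the C15 ketone in a five-membered Cram chelate and also acidifies the enal γ-hydrogens for deprotonation by the amine, so that dienolate carbon C4 closes the five-membered ring (5-enolexo-exo-trig) on the ketone face anti to C13 (C15 becomes R) with the enal arm trans to the bulky C14 chain (C4 becomes S, E-enal restored), the closest known reactions being MgBr2/amine direct aldol additions, chelation-controlled additions to α-alkoxy ketones and base-mediated intramolecular vinylogous aldol cyclisations.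

**Step 11**
Reactants: 20
Product: 22 target diacetate, via 14-monoacetate 21 (not isolated)
Conditions: Ac2O, DMAP, pyridine, 0 → 45 °C
Reagents that add atoms: acetic anhydride CC(=O)OC(C)=O
Why: DMAP-catalysed acetylation takes the secondary C14–OH first and the hindered tertiary C15–OH on warming, with no stereocentre affected and a base too weak to trigger vinylogous β-elimination of the C3 or C15 esters.

**Compound list**
1 | methylglyoxal (2-oxopropanal) | CC(=O)C=O | starting material
2 | (E)-crotylboronic acid pinacol ester | C/C=C/CB1OC(C)(C)C(C)(C)O1 | starting material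
3 | (3R,4R)-4-methyl-3-[(4,4,5,5-tetramethyl-1,3,2-dioxaborolan-2-yl)oxy]hex-5-en-2-one | CC1(C)OB(O[C@H]([C@H](C)C=C)C(C)=O)OC1(C)C | intermediate
4 | (3R,4R)-3-hydroxy-4-methylhex-5-en-2-one | O[C@H]([C@H](C)C=C)C(C)=O | intermediate
5 | dilithium (3R,4R)-4-methylhexa-1,5-diene-2,3-diolate | [Li+].[Li+].[O-][C@H]([C@H](C)C=C)C(=C)[O-] | intermediate
6 | (3R,4R)-4-methyl-2,3-bis[(triethylsilyl)oxy]hexa-1,5-diene | CC[Si](CC)(CC)O[C@H]([C@H](C)C=C)C(=C)O[Si](CC)(CC)CC | intermediate
7 | propanal | CCC=O | starting material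
8 | (2R,5R,6R)-2,6-dimethyl-4-oxo-5-[(triethylsilyl)oxy]oct-7-enal | CC[Si](CC)(CC)O[C@H]([C@H](C)C=C)C(=O)C[C@@H](C)C=O | intermediate
9 | tiglaldehyde, (E)-2-methylbut-2-enal | C/C=C(\C)C=O | starting material
10 | (1E)-1-[(tert-butyldimethylsilyl)oxy]-2-methylbuta-1,3-diene | C=C/C(C)=C/O[Si](C)(C)C(C)(C)C | intermediate
11 | (2E,5R,6R,9R,10R)-5-[(difluoroboranyl)oxy]-2,6,10-trimethyl-8-oxo-9-[(triethylsilyl)oxy]dodeca-2,11-dienal | CC[Si](CC)(CC)O[C@H]([C@H](C)C=C)C(=O)C[C@@H](C)[C@H](OB(F)F)C/C=C(\C)C=O | intermediate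
12 | (2E,5R,6R,9R,10R)-5-hydroxy-2,6,10-trimethyl-8-oxo-9-[(triethylsilyl)oxy]dodeca-2,11-dienal | CC[Si](CC)(CC)O[C@H]([C@H](C)C=C)C(=O)C[C@@H](C)[C@H](O)C/C=C(\C)C=O | intermediate
13 | (2E,5R,6R,9R,10R)-2,6,10-trimethyl-1,8-dioxo-9-[(triethylsilyl)oxy]dodeca-2,11-dien-5-yl benzoate | CC[Si](CC)(CC)O[C@H]([C@H](C)C=C)C(=O)C[C@@H](C)[C@H](OC(=O)c1ccccc1)C/C=C(\C)C=O | intermediate
14 | 3-methylbut-2-en-1-ylmagnesium chloride | CC(C)=CC[Mg]Cl | starting material
15 | N-methoxy-N-methylacetamide | CC(=O)N(C)OC | starting material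
16 | chloromagnesium 2-[methoxy(methyl)amino]-3,3-dimethylpent-4-en-2-olate | CC(O[Mg]Cl)(N(C)OC)C(C)(C)C=C | intermediate
17 | 3,3-dimethylpent-4-en-2-one | CC(=O)C(C)(C)C=C | intermediate
18 | (2E,5R,6R,9R,10R,11E)-2,6,10,13,13-pentamethyl-1,8,14-trioxo-9-[(triethylsilyl)oxy]pentadeca-2,11-dien-5-yl benzoate | CC[Si](CC)(CC)O[C@H]([C@H](C)/C=C/C(C)(C)C(C)=O)C(=O)C[C@@H](C)[C@H](OC(=O)c1ccccc1)C/C=C(\C)C=O | intermediate
19 | (2E,5R,6R,9R,10R,11E)-9-hydroxy-2,6,10,13,13-pentamethyl-1,8,14-trioxopentadeca-2,11-dien-5-yl benzoate | O[C@H]([C@H](C)/C=C/C(C)(C)C(C)=O)C(=O)C[C@@H](C)[C@H](OC(=O)c1ccccc1)C/C=C(\C)C=O | intermediate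
20 | (1S,2S,3R,5R)-3-hydroxy-3-[(1R,2R,3E)-1-hydroxy-2,5,5-trimethyl-6-oxohept-3-en-1-yl]-5-methyl-2-[(1E)-2-methyl-3-oxoprop-1-en-1-yl]cyclopentyl benzoate | O[C@H]([C@H](C)/C=C/C(C)(C)C(C)=O)[C@@]1(O)C[C@@H](C)[C@H](OC(=O)c2ccccc2)[C@@H]1/C=C(\C)C=O | intermediate
21 | (1S,2S,3R,5R)-3-[(1R,2R,3E)-1-acetoxy-2,5,5-trimethyl-6-oxohept-3-en-1-yl]-3-hydroxy-5-methyl-2-[(1E)-2-methyl-3-oxoprop-1-en-1-yl]cyclopentyl benzoate | CC(=O)O[C@H]([C@H](C)/C=C/C(C)(C)C(C)=O)[C@@]1(O)C[C@@H](C)[C@H](OC(=O)c2ccccc2)[C@@H]1/C=C(\C)C=O | intermediate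
22 | (1S,2S,3R,5R)-3-acetoxy-3-[(1R,2R,3E)-1-acetoxy-2,5,5-trimethyl-6-oxohept-3-en-1-yl]-5-methyl-2-[(1E)-2-methyl-3-oxoprop-1-en-1-yl]cyclopentyl benzoate (CNP0489076.2) | CC(=O)O[C@H]([C@H](C)/C=C/C(C)(C)C(C)=O)[C@@]1(OC(C)=O)C[C@@H](C)[C@H](OC(=O)c2ccccc2)[C@@H]1/C=C(\C)C=O | target

**Totals**
Total steps: 11 (9 in the main line plus steps 4 and 7, which prepare 10 and 17).
Longest linear sequence: 9 (steps 1, 2, 3, 5, 6, 8, 9, 10, 11).

**Steps most likely to fail, with fallbacks**

Step 10 (ring closure). The dienolate could expel the C3 benzoate by vinylogous E1cB, the C14 α-ketol could epimerise, or the benzoate could migrate to the new alkoxides. The fallback closes the ring before acylation, on a substrate with no leaving group at C3 and two templating alkoxides. It sets out from 12. Cross-metathesis with 17 (catalyst of step 8) gives (2E,5R,6R,9R,10R,11E)-5-hydroxy-2,6,10,13,13-pentamethyl-8,14-dioxo-9-[(triethylsilyl)oxy]pentadeca-2,11-dienal F1. HF·pyridine then gives (2E,5R,6R,9R,10R,11E)-5,9-dihydroxy-2,6,10,13,13-pentamethyl-8,14-dioxopentadeca-2,11-dienal F2. MgBr2·OEt2/i-Pr2NEt, now with a C3–O–Mg–O=C15 bridge that enforces the cis-3,15-diol in addition to the C14 chelate, closes it to (1S,2S,3R,5R)-3-[(1R,2R,3E)-1-hydroxy-2,5,5-trimethyl-6-oxohept-3-en-1-yl]-5-methyl-2-[(1E)-2-methyl-3-oxoprop-1-en-1-yl]cyclopentane-1,3-diol F3. Benzoyl chloride/pyridine at −40 °C acylates the least hindered hydroxyl (ring C3–OH; C14–OH is neopentyl-like and C15–OH tertiary), and the route is rejoined at 20.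

Step 8 (cross-metathesis of two hindered olefins). If the vinyl group on the quaternary carbon of 17 will not couple with the α-branched vinyl group of 13, the C10–C11 bond is made instead of the C11=C12 bond. The fallback sets out from 13. Cross-metathesis with the unhindered vinylboronic acid pinacol ester gives (2E,5R,6R,9R,10R,11E)-2,6,10-trimethyl-1,8-dioxo-12-(4,4,5,5-tetramethyl-1,3,2-dioxaborolan-2-yl)-9-[(triethylsilyl)oxy]dodeca-2,11-dien-5-yl benzoate F4. Aqueous KHF2 in MeOH converts the boronate and removes the silyl ether, giving potassium [(1E,3R,4R,7R,8R,10E)-8-(benzoyloxy)-4-hydroxy-3,7,11-trimethyl-5,12-dioxododeca-1,10-dien-1-yl]trifluoroborate F5. Visible-light photoredox coupling with 3-bromo-3-methylbutan-2-one (fac-Ir(ppy)3, blue light) follows: the tertiary α-keto radical adds at the boron-bearing carbon, oxidation gives a β-boryl cation, and loss of BF3 restores the E-alkene. The route is rejoined at 19.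

Step 3 (oxidative enolation on a functionalised enol silane). If the cerium-mediated coupling gives poor yield or selectivity, the polarity is reversed and no stoichiometric oxidant is used. The fallback sets out from 6. N-bromosuccinimide in THF at −78 °C reacts only at the enol silane and gives (3R,4R)-1-bromo-4-methyl-3-[(triethylsilyl)oxy]hex-5-en-2-one F6. Photoredox organocatalytic α-alkylation of propanal 7 with F6 follows (Ru(bpy)3Cl2, the same imidazolidinone, 2,6-lutidine, DMF, visible light), in which the electrophilic α-keto radical adds to the Si face of the chiral enamine. The route is rejoined at 8.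

**Further compounds**
F1 | step 10 | (2E,5R,6R,9R,10R,11E)-5-hydroxy-2,6,10,13,13-pentamethyl-8,14-dioxo-9-[(triethylsilyl)oxy]pentadeca-2,11-dienal | CC[Si](CC)(CC)O[C@H]([C@H](C)/C=C/C(C)(C)C(C)=O)C(=O)C[C@@H](C)[C@H](O)C/C=C(\C)C=O
F2 | step 10 | (2E,5R,6R,9R,10R,11E)-5,9-dihydroxy-2,6,10,13,13-pentamethyl-8,14-dioxopentadeca-2,11-dienal | O[C@H]([C@H](C)/C=C/C(C)(C)C(C)=O)C(=O)C[C@@H](C)[C@H](O)C/C=C(\C)C=O
F3 | step 10 | (1S,2S,3R,5R)-3-[(1R,2R,3E)-1-hydroxy-2,5,5-trimethyl-6-oxohept-3-en-1-yl]-5-methyl-2-[(1E)-2-methyl-3-oxoprop-1-en-1-yl]cyclopentane-1,3-diol | O[C@H]([C@H](C)/C=C/C(C)(C)C(C)=O)[C@@]1(O)C[C@@H](C)[C@H](O)[C@@H]1/C=C(\C)C=O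
F4 | step 8 | (2E,5R,6R,9R,10R,11E)-2,6,10-trimethyl-1,8-dioxo-12-(4,4,5,5-tetramethyl-1,3,2-dioxaborolan-2-yl)-9-[(triethylsilyl)oxy]dodeca-2,11-dien-5-yl benzoate | CC[Si](CC)(CC)O[C@H]([C@H](C)/C=C/B1OC(C)(C)C(C)(C)O1)C(=O)C[C@@H](C)[C@H](OC(=O)c1ccccc1)C/C=C(\C)C=O
F5 | step 8 | potassium [(1E,3R,4R,7R,8R,10E)-8-(benzoyloxy)-4-hydroxy-3,7,11-trimethyl-5,12-dioxododeca-1,10-dien-1-yl]trifluoroborate | [K+].O[C@H]([C@H](C)/C=C/[B-](F)(F)F)C(=O)C[C@@H](C)[C@H](OC(=O)c1ccccc1)C/C=C(\C)C=O
F6 | step 3 | (3R,4R)-1-bromo-4-methyl-3-[(triethylsilyl)oxy]hex-5-en-2-one | CC[Si](CC)(CC)O[C@H]([C@H](C)C=C)C(=O)CBr
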